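The readings are simulated for an exercise.

25 h is what winter, summer and dusk each get at their own temperature, so I ask how far that time lies past the hour at which the climb of mono adduct flattens.

common to all: coupling partner 0.475 M
- red: substrate 0.25 M; temperature 90 °C; run made earlier
- amber: substrate 0.38 M; temperature 110 °C; run made earlier
- winter: substrate 0.50 M; temperature 110 °C; time 25 h
- summer: substrate 0.50 M; temperature 125 °C; time 25 h
- dusk: substrate 0.50 M; temperature 95 °C; time 25 h

- red (time / h: mono adduct / %): 6.00: 3.3; 10.0: 3.0; 15.0: 1.7; 20.0: 3.7; 30.0: 5.8; 60.0: 9.6; 72.0: 9.9
- amber (time / h: mono adduct / %): 2.50: 3.5; 4.00: 4.6; 6.00: 6.1; 8.00: 9.1; 12.0: 12.8; 20.0: 12.8; 30.0: 16.3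

(scatter of a reading: 1 percentage point)

* which flask leads in amount of mono adduct, in percent of the substrate charged ("all alike" within 1.5 percentage points) (winter / summer / dusk / all alike)
* how much mono adduct is there at the end, in percent of the substrate charged: winter
* how much mono adduct is there at the end, in percent of the substrate charged: summer
* how much mono adduct is there at the end, in percent of the substrate charged: dusk

- for released group the crystals are counted in
- as a solid, counted per litre of solution: crystals
- the numbers in the tables scatter by 1 percentage point (one standard deviation)
- reactions considered so far: substrate + coupling partner -> mono adduct + released group; substrate + coupling partner -> other mono adduct + released group; coupling partner + mono adduct -> bis adduct + released group; coupling partner + other mono adduct -> bis adduct + released group; mono adduct -> over-reaction product; coupling partner <-> dormant form; crystals <-> released group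

Mono adduct is a consecutive-reaction intermediate: substrate and coupling partner make it, and it goes on to bis adduct and over-reaction product. Amber reads 12.8% at 12.0 h and again 12.8% at 20.0 h, before a late 16.3% at 30.0 h. Red reads 9.6% at 60.0 h and 9.9% at 72.0 h. I call the hours until the main climb of mono adduct flattens the turning time 12.0 h, as read in amber, and I take it over for winter, which has amber's temperature and partner charge but more substrate. Red's flattening against amber's gives a factor of 5.00, a reading that carries the scatter; the two runs differ in temperature, 90 °C against 110 °C, and in substrate, 0.25 M against 0.38 M, and I choose to lay the whole factor on temperature.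

Spreading that factor evenly over the degrees gives my ladder. I reckon summer to turn at 3.59 h, earlier than winter, then comes the asked 25 h, and I reckon dusk to turn later still, at 40.1 h. So I put the end of dusk at 0.623 of a turning time, expect it still climbing, and reckon it near 7.97%. I put the end of winter at 2.08 turning times, among amber's readings of 12.8% to 16.3%. Summer ends at 6.97, further out than amber's last reading at 2.50, so I read no level for it and bet narrowly on winter.

The forecast differs: it names summer as leader, with 14% for winter, 19% for summer and 7% for dusk, and says of summer that slowing “probably caps it near 20%, possibly past its peak”.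

Winter leads with 13.1%, against 9.36% for summer and 6.88% for dusk.

    substrate + coupling partner → mono adduct + released group (k = 9.55 × 10⁻⁶ M⁻¹ s⁻¹, Ea = 110 kJ mol⁻¹)
    substrate + coupling partner → other mono adduct + released group (k = 1.09 × 10⁻⁵ M⁻¹ s⁻¹, Ea = 83.0 kJ mol⁻¹)
    coupling partner + mono adduct → bis adduct + released group (k = 6.13 × 10⁻⁶ M⁻¹ s⁻¹, Ea = 108 kJ mol⁻¹)
    coupling partner + other mono adduct → bis adduct + released group (k = 1.67 × 10⁻⁶ M⁻¹ s⁻¹, Ea = 102 kJ mol⁻¹)
    mono adduct → over-reaction product (k = 4.95 × 10⁻⁶ s⁻¹, Ea = 120 kJ mol⁻¹)
    coupling partner ⇌ dormant form (K = 0.590, k = 7.30 × 10⁻⁶ s⁻¹, Ea = 122 kJ mol⁻¹, ΔH = −21.0 kJ mol⁻¹)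
    crystals ⇌ released group, rate k7*(cs7 - [released group]) while solid is left; crystals form when [released group] > cs7 (solubility = 0.0720 M, k = 0.00214 s⁻¹)
    (constants at 110 °C)

Summer held 13.5% of mono adduct at 12.5 h and 9.36% at 25.0 h, by my reckoning 6.97 turning times out, with over-reaction product at 21.2%. The neighbour, run like dusk but at 120 °C, has a reckoned turning time of 5.37 h. That puts its end at 4.66 turning times, beyond winter and short of summer, and it holds 12.2% of mono adduct.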